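**Retrosynthetic overview**
- The plan rests on the acyloin in carbocyclic ring B of the isochromene core (C1, O2, C3, C4, C4a, C5–C8, C8a): the C7 methyl carbinol adjoins the C8 ketone, so C7–C8 is cut into an acyl anion at C8 (a formyl group on C8a) and the C7 ketone of a C6/C7 dione.
- Target 20 ⇒ tertiary alcohol 19 (acetylation) ⇒ monocyclic 3-formyl-4-pyranylidene chlorodione 18 (carbene-catalysed crossed benzoin; ring B is closed last).
- 18 ⇒ 16 (oxidation at C7, chlorination at C5) ⇒ pyranone acetal 13 + but-3-yn-2-ol (acetylide addition to C4a=O, then Meyer–Schuster shift brings in C5–C7).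
- 13 ⇒ dienoyl Meldrum's acid 9 + 1,3,3-trimethoxypropene (acylketene hetero-Diels–Alder; pyran ring A is formed first). C8 enters with the dienophile as an acetal on C8a, because electrophilic formylation of a finished pyranylidene would be expected to favour C4 (activated by O2 and the dienyl group) over C8a.
- 9 ⇒ dienoic acid 7 ⇒ enal 4 ⇒ (S)-2-methylbutan-1-ol 1, the source of the C13 stereocentre.

Key step: step 10

Assumption: isochromene atom numbers (side chain C9–C13, stereocentre C13) are used for all intermediates; both triazolium antipodes are commercial, and the one that gives the (7S) carbinol is fixed by the first run; the push–pull C4a=C5 bond of 16–18 is taken to equilibrate, so one geometry is drawn.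

**Step 1**
Reactants: 1 (S)-2-methylbutan-1-ol
Product: 2 (S)-2-methylbutanal
Conditions: TEMPO (cat.), KBr (cat.), aq. NaOCl, NaHCO3, CH2Cl2/H2O, 0 °C
Reagents that add atoms: none
Why: The nitroxyl-catalysed hypochlorite oxidation stops at the aldehyde, and the buffered two-phase medium at 0 °C should leave the enolisable α-stereocentre (future C13) untouched.

**Step 2**
Reactants: 2 (S)-2-methylbutanal; 3 2-(triphenylphosphoranylidene)propanal
Product: 4 (2E,4S)-2,4-dimethylhex-2-enal
Conditions: toluene, 85 °C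
Reagents that add atoms: none
Why: Wittig olefination with the stabilised, non-basic formyl ylide should give the E-trisubstituted enal without epimerising the α-centre of 2.

**Step 3**
Reactants: 4 (2E,4S)-2,4-dimethylhex-2-enal; 5 triethyl phosphonoacetate
Product: 6 ethyl (2E,4E,6S)-4,6-dimethylocta-2,4-dienoate
Conditions: NaH, THF, 0 °C → rt
Reagents that add atoms: none
Why: The Horner–Wadsworth–Emmons reaction of the stabilised phosphonate anion is E-selective, and the α-methyl enal cannot enolise at C2, so the γ-stereocentre should survive.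

**Step 4**
Reactants: 6 ethyl (2E,4E,6S)-4,6-dimethylocta-2,4-dienoate
Product: 7 (2E,4E,6S)-4,6-dimethylocta-2,4-dienoic acid
Conditions: LiOH·H2O, THF/MeOH/H2O, rt; then 1 M HCl
Reagents that add atoms: lithium hydroxide, [Li+].[OH-]
Why: Saponification of an unhindered conjugated ethyl ester is mild enough to leave the diene geometry and the stereocentre unchanged.

**Step 5**
Reactants: 7 (2E,4E,6S)-4,6-dimethylocta-2,4-dienoic acid; 8 Meldrum's acid (2,2-dimethyl-1,3-dioxane-4,6-dione)
Product: 9 5-[(2E,4E,6S)-1-hydroxy-4,6-dimethylocta-2,4-dien-1-ylidene]-2,2-dimethyl-1,3-dioxane-4,6-dione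
Conditions: DCC, DMAP, CH2Cl2, 0 °C → rt
Reagents that add atoms: none
Why: Carbodiimide activation with DMAP acyl transfer (Steglich-type) C-acylates the acidic methylene of Meldrum's acid, and the product rests as its stable enol.

**Step 6**
Reactants: 9 dienoyl Meldrum's acid; 10 (E)-1,3,3-trimethoxyprop-1-ene
Product: 13 5-(dimethoxymethyl)-2-[(1E,3E,5S)-3,5-dimethylhepta-1,3-dien-1-yl]-4H-pyran-4-one, via acylketene 11 (not isolated), via methoxydihydropyranone 12 (not isolated)
Conditions: 10 (excess), toluene, 95 °C; then DBU (cat.), rt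
Reagents that add atoms: none
Why: Thermal loss of acetone and CO2 from 9 releases the acylketene, which undergoes a hetero-Diels–Alder reaction with the enol ether (its acetal-bearing β-carbon, future C8a, bonds to the ketene carbon C4a and the acyl oxygen to the methoxy-bearing carbon C1), and E1cB loss of methanol then gives the γ-pyrone with C8 fixed on C8a.

**Step 7**
Reactants: 13 pyranone acetal; 14 but-3-yn-2-ol (racemic)
Product: 16 (4Z)-6-[(1E,3E,5S)-3,5-dimethylhepta-1,3-dien-1-yl]-4-(3-hydroxy-2-oxobutylidene)-4H-pyran-3-carbaldehyde, via alkynyl pyranol 15 (not isolated)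
Conditions: 14, n-BuLi (2 equiv per 14), THF, −78 → −20 °C; add 13, −78 → 0 °C; then 1 M HCl, THF, 0 °C → rt
Reagents that add atoms: water, O
Why: The slim, hard dilithio acetylide should add 1,2 to the pyranone carbonyl; on acidification the carbinol ionises to a 4-alkynylpyrylium ion that is hydrated at the distal alkyne carbon (Meyer–Schuster rearrangement) to the push–pull 4-(acylmethylene)pyran, and the now vinylogous acetal is hydrolysed to the aldehyde in the same medium.

**Step 8**
Reactants: 16 hydroxy ketone aldehyde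
Product: 17 (4E)-4-(1-chloro-3-hydroxy-2-oxobutylidene)-6-[(1E,3E,5S)-3,5-dimethylhepta-1,3-dien-1-yl]-4H-pyran-3-carbaldehyde
Conditions: NCS, CH2Cl2, −20 → 0 °C, dark
Reagents that add atoms: N-chlorosuccinimide, O=C1CCC(=O)N1Cl
Why: C5 is the α-carbon of a doubly vinylogous ester and the most nucleophilic site (C8a is substituted and C4 less activated), so electrophilic chlorination and loss of the proton should give the vinyl chloride, as in the C5 halogenation of azaphilone cores.

**Step 9**
Reactants: 17 chloro hydroxy ketone aldehyde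
Product: 18 (4E)-4-(1-chloro-2,3-dioxobutylidene)-6-[(1E,3E,5S)-3,5-dimethylhepta-1,3-dien-1-yl]-4H-pyran-3-carbaldehyde
Conditions: Dess–Martin periodinane, CH2Cl2, 0 °C → rt; used directly
Reagents that add atoms: none
Why: Dess–Martin oxidation converts the only carbinol (C7) into the ketone of the C6/C7 dione without touching the aldehyde, the diene or the vinyl chloride.

**Step 10**
Reactants: 18 3-formyl-4-pyranylidene chlorodione
Product: 19 (7S)-5-chloro-3-[(1E,3E,5S)-3,5-dimethylhepta-1,3-dien-1-yl]-7-hydroxy-7-methyl-6H-isochromene-6,8(7H)-dione (7-epi-deacetylsclerotiorin)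
Conditions: cis-2-(pentafluorophenyl)-5a,10b-dihydro-4H,6H-indeno[2,1-b][1,2,4]triazolo[4,3-d][1,4]oxazin-2-ium tetrafluoroborate (15 mol %; the antipode that gives 7S), Et3N (15 mol %), toluene, 0 °C → rt, argon
Reagents that add atoms: none
Why: The triazolylidene released by Et3N adds to the C8 formyl group and proton transfer gives the Breslow enaminol, an acyl-anion equivalent at C8 that attacks the C7 ketone; proton transfer and expulsion of the carbene then leave the C8 ketone and the C7 tertiary alcohol. The closest known reaction type is the enantioselective carbene-catalysed intramolecular crossed aldehyde–ketone benzoin cyclisation of keto-aldehydes to six-membered α-ketols, applied here to a vinylogous formate aldehyde and an α-dione acceptor. Ring B (C8, C8a, C4a, C5, C6, C7) closes by 6-exo-trig attack on the C7 carbonyl, which the low rotation barrier of the push–pull C4a=C5 bond should make accessible from either alkene isomer of 18. The new C7 stereocentre is under catalyst control: the indane wall of the aminoindanol backbone shields one face of the enaminol so that the C7 carbonyl is engaged on one diastereotopic face, the remote C13 centre having no influence. The step needs attack at C7 and not at C6 (five-membered closure), and acyl-anion and not homoenolate reactivity; the first should follow because C6 is a vinylogous ester carbonyl deactivated by O2 whereas C7 is a ketone activated by the neighbouring carbonyl, the second because the electron-poor N-pentafluorophenyl carbene and the six-membered intramolecular trajectory favour the C8 nucleophile.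

**Step 11**
Reactants: 19 7-epi-deacetylsclerotiorin
Product: 20 (7S)-5-chloro-3-[(1E,3E,5S)-3,5-dimethylhepta-1,3-dien-1-yl]-7-methyl-6,8-dioxo-7,8-dihydro-6H-isochromen-7-yl acetate (7-epi-sclerotiorin)
Conditions: Ac2O, DMAP (cat.), Et3N, CH2Cl2, 0 °C → rt
Reagents that add atoms: acetic anhydride, CC(=O)OC(C)=O
Why: DMAP-catalysed acetylation esterifies the hindered tertiary α-ketol oxygen without breaking any bond to C7, so the (7S) configuration is retained.

**Compound list**
1 | (S)-2-methylbutan-1-ol | CC[C@H](C)CO | starting material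
2 | (S)-2-methylbutanal | CC[C@H](C)C=O | intermediate
3 | 2-(triphenylphosphoranylidene)propanal | CC(C=O)=P(c1ccccc1)(c1ccccc1)c1ccccc1 | starting material
4 | (2E,4S)-2,4-dimethylhex-2-enal | CC[C@H](C)/C=C(C)/C=O | intermediate
5 | triethyl phosphonoacetate | CCOC(=O)CP(=O)(OCC)OCC | starting material
6 | ethyl (2E,4E,6S)-4,6-dimethylocta-2,4-dienoate | CC[C@H](C)/C=C(C)/C=C/C(=O)OCC | intermediate
7 | (2E,4E,6S)-4,6-dimethylocta-2,4-dienoic acid | CC[C@H](C)/C=C(C)/C=C/C(=O)O | intermediate
8 | Meldrum's acid (2,2-dimethyl-1,3-dioxane-4,6-dione) | CC1(C)OC(=O)CC(=O)O1 | starting material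
9 | 5-[(2E,4E,6S)-1-hydroxy-4,6-dimethylocta-2,4-dien-1-ylidene]-2,2-dimethyl-1,3-dioxane-4,6-dione | CC[C@H](C)/C=C(C)/C=C/C(O)=C1C(=O)OC(C)(C)OC1=O | intermediate
10 | (E)-1,3,3-trimethoxyprop-1-ene | CO/C=C/C(OC)OC | starting material
11 | (4E,6E,8S)-6,8-dimethyl-3-oxodeca-1,4,6-trien-1-one (acylketene) | CC[C@H](C)/C=C(C)/C=C/C(=O)C=C=O | intermediate
12 | 3-(dimethoxymethyl)-6-[(1E,3E,5S)-3,5-dimethylhepta-1,3-dien-1-yl]-2-methoxy-2,3-dihydro-4H-pyran-4-one (diastereomers at C1 and C8a) | CC[C@H](C)/C=C(C)/C=C/C1=CC(=O)C(C(OC)OC)C(OC)O1 | intermediate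
13 | 5-(dimethoxymethyl)-2-[(1E,3E,5S)-3,5-dimethylhepta-1,3-dien-1-yl]-4H-pyran-4-one | CC[C@H](C)/C=C(C)/C=C/C1=CC(=O)C(C(OC)OC)=CO1 | intermediate
14 | but-3-yn-2-ol (racemic) | CC(O)C#C | starting material
15 | 3-(dimethoxymethyl)-6-[(1E,3E,5S)-3,5-dimethylhepta-1,3-dien-1-yl]-4-(3-hydroxybut-1-yn-1-yl)-4H-pyran-4-ol (diastereomers at C4a and C7) | CC[C@H](C)/C=C(C)/C=C/C1=CC(O)(C#CC(C)O)C(C(OC)OC)=CO1 | intermediate
16 | (4Z)-6-[(1E,3E,5S)-3,5-dimethylhepta-1,3-dien-1-yl]-4-(3-hydroxy-2-oxobutylidene)-4H-pyran-3-carbaldehyde (both C7 epimers) | CC[C@H](C)/C=C(C)/C=C/C1=C/C(=C/C(=O)C(C)O)C(C=O)=CO1 | intermediate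
17 | (4E)-4-(1-chloro-3-hydroxy-2-oxobutylidene)-6-[(1E,3E,5S)-3,5-dimethylhepta-1,3-dien-1-yl]-4H-pyran-3-carbaldehyde (both C7 epimers) | CC[C@H](C)/C=C(C)/C=C/C1=C/C(=C(\Cl)C(=O)C(C)O)C(C=O)=CO1 | intermediate
18 | (4E)-4-(1-chloro-2,3-dioxobutylidene)-6-[(1E,3E,5S)-3,5-dimethylhepta-1,3-dien-1-yl]-4H-pyran-3-carbaldehyde | CC[C@H](C)/C=C(C)/C=C/C1=C/C(=C(\Cl)C(=O)C(C)=O)C(C=O)=CO1 | intermediate
19 | (7S)-5-chloro-3-[(1E,3E,5S)-3,5-dimethylhepta-1,3-dien-1-yl]-7-hydroxy-7-methyl-6H-isochromene-6,8(7H)-dione | CC[C@H](C)/C=C(C)/C=C/C1=CC2=C(Cl)C(=O)[C@@](C)(O)C(=O)C2=CO1 | intermediate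
20 | 7-epi-sclerotiorin, (7S)-5-chloro-3-[(1E,3E,5S)-3,5-dimethylhepta-1,3-dien-1-yl]-7-methyl-6,8-dioxo-7,8-dihydro-6H-isochromen-7-yl acetate | CC[C@H](C)/C=C(C)/C=C/C1=CC2=C(Cl)C(=O)[C@@](C)(OC(C)=O)C(=O)C2=CO1 | target

Total step count: 11. Longest linear sequence: 11 steps (1 → 20).

**Steps most likely to fail**

1. Step 10. The carbene may add at C1 and open the pyran ring, the extended Breslow intermediate may be protonated at C1 (homoenolate path) before C–C bond formation, facial discrimination at C7 may be poor, or retro-benzoin may erode the C7 configuration. Fallback: it sets out from 17 and closes the same C7–C8 bond with normal polarity. The α-hydroxy ketone of 17 has a single enolisable position (C7–H); its enolate (LiHMDS, THF, −78 °C) should add to the C8 aldehyde in an intramolecular aldol reaction to give 5-chloro-3-[(1E,3E,5S)-3,5-dimethylhepta-1,3-dien-1-yl]-7,8-dihydroxy-7-methyl-7,8-dihydro-6H-isochromen-6-one F1 as a mixture at C7 and C8. Selective oxidation of the secondary allylic C8 alcohol (MnO2, CH2Cl2) would then give the C7 epimers of the ketol, from which the (7S) isomer is separated by HPLC on a chiral stationary phase. The fallback comes back to the route at 19.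

2. Step 6. The acetal-bearing enol ether may react too slowly, so that acylketene dimerisation takes over, or the acidic acyl Meldrum's acid may ionise the allylic acetal. Fallback: it sets out from 9 and brings in C8 after the ring is made. Thermolysis of 9 with butyl vinyl ether (toluene, 90 °C) should give 2-butoxy-6-[(1E,3E,5S)-3,5-dimethylhepta-1,3-dien-1-yl]-2,3-dihydro-4H-pyran-4-one F2. Its only enolisable carbon (C8a) is aminomethylenated with tert-butoxybis(dimethylamino)methane (toluene, 60 °C) to 2-butoxy-3-[(dimethylamino)methylidene]-6-[(1E,3E,5S)-3,5-dimethylhepta-1,3-dien-1-yl]-2,3-dihydro-4H-pyran-4-one F3. Aqueous acid (1 M HCl, THF) removes butanol and dimethylamine to give 6-[(1E,3E,5S)-3,5-dimethylhepta-1,3-dien-1-yl]-4-oxo-4H-pyran-3-carbaldehyde F4, and acetalisation (HC(OMe)3, MeOH, TsOH cat.) comes back to the route at 13.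

3. Step 7. The acetylide may add in conjugate fashion at the unsubstituted C1, or water may capture the alkynylpyrylium ion at C1 with ring opening in place of hydration at the alkyne terminus. Fallback: it sets out from 13 and builds C5–C7 by methyl addition and acylation. MeMgBr (THF, −78 → 0 °C) should give 3-(dimethoxymethyl)-6-[(1E,3E,5S)-3,5-dimethylhepta-1,3-dien-1-yl]-4-methyl-4H-pyran-4-ol F5. Dehydration (MsCl, iPr2NEt, CH2Cl2, −40 °C) gives the anhydrobase 5-(dimethoxymethyl)-2-[(1E,3E,5S)-3,5-dimethylhepta-1,3-dien-1-yl]-4-methylidene-4H-pyran F6. It is C-acylated in the same flask at the exocyclic carbon with commercial 2-acetoxypropanoyl chloride to 4-[3-(dimethoxymethyl)-6-[(1E,3E,5S)-3,5-dimethylhepta-1,3-dien-1-yl]-4H-pyran-4-ylidene]-3-oxobutan-2-yl acetate F7. Methanolysis of the acetate (K2CO3, MeOH) and acetal hydrolysis (1 M HCl, THF) come back to the route at 16.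

**Further compounds**
F1 | step 10 | 5-chloro-3-[(1E,3E,5S)-3,5-dimethylhepta-1,3-dien-1-yl]-7,8-dihydroxy-7-methyl-7,8-dihydro-6H-isochromen-6-one (stereoisomers at C7 and C8) | CC[C@H](C)/C=C(C)/C=C/C1=CC2=C(Cl)C(=O)C(C)(O)C(O)C2=CO1
F2 | step 6 | 2-butoxy-6-[(1E,3E,5S)-3,5-dimethylhepta-1,3-dien-1-yl]-2,3-dihydro-4H-pyran-4-one | CC[C@H](C)/C=C(C)/C=C/C1=CC(=O)CC(OCCCC)O1
F3 | step 6 | 2-butoxy-3-[(dimethylamino)methylidene]-6-[(1E,3E,5S)-3,5-dimethylhepta-1,3-dien-1-yl]-2,3-dihydro-4H-pyran-4-one | CC[C@H](C)/C=C(C)/C=C/C1=CC(=O)C(=CN(C)C)C(OCCCC)O1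
F4 | step 6 | 6-[(1E,3E,5S)-3,5-dimethylhepta-1,3-dien-1-yl]-4-oxo-4H-pyran-3-carbaldehyde | CC[C@H](C)/C=C(C)/C=C/C1=CC(=O)C(C=O)=CO1
F5 | step 7 | 3-(dimethoxymethyl)-6-[(1E,3E,5S)-3,5-dimethylhepta-1,3-dien-1-yl]-4-methyl-4H-pyran-4-ol | CC[C@H](C)/C=C(C)/C=C/C1=CC(C)(O)C(C(OC)OC)=CO1
F6 | step 7 | 5-(dimethoxymethyl)-2-[(1E,3E,5S)-3,5-dimethylhepta-1,3-dien-1-yl]-4-methylidene-4H-pyran | CC[C@H](C)/C=C(C)/C=C/C1=CC(=C)C(C(OC)OC)=CO1
F7 | step 7 | 4-[3-(dimethoxymethyl)-6-[(1E,3E,5S)-3,5-dimethylhepta-1,3-dien-1-yl]-4H-pyran-4-ylidene]-3-oxobutan-2-yl acetate | CC[C@H](C)/C=C(C)/C=C/C1=C/C(=C/C(=O)C(C)OC(C)=O)C(C(OC)OC)=CO1
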